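Assumption: the SMILES is taken as authoritative (6‑oxo‑8(17)‑ene, 2α‑Cl, 12S,13R). Labdane numbering is used: C17 is the carbon on C8, the side chain is C9–C11–C12(OH)–C13, and the imide is C13–C14–C15(=O)–N–C16(=O). α is the face of H‑5/H‑9; β is the face of the C10 methyl. The route is a paper design and has not been run; the SMILES in the compound list are definitive for stereochemistry.

## Retrosynthetic overview

1. The target comes from kinetic deconjugation of the Δ7‑6‑ketone **14**; the ring‑B oxidation comes from allylic oxidation of a Δ7 alkene made from the 8α‑oxygen of sclareolide.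
2. The imide comes from ammonolysis of the trans β‑carbethoxy‑γ‑lactone **11**, which comes from iodolactonization of the γ,δ‑unsaturated amide **9** (C12–O set trans to C13).
3. Key step: Eschenmoser–Claisen [3,3] rearrangement of allylic alcohol **7** forms C13–C14 and relays the C11 carbinol chirality to C13.
4. The C11 carbinol comes from substrate‑controlled α‑hydroxylation (then inversion) of 2α‑chlorosclareolide; C2–Cl comes from substrate‑controlled C–H chlorination.
5. Rings A and B (C5, C9, C10) are bought in (+)‑sclareolide; the only ring built is the γ‑lactone (step 7), which is converted to the succinimide (step 11).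

## Route

**Step 1**
Reactants: **1** (+)‑sclareolide
Product: **2** 2α‑chlorosclareolide
Conditions: N‑chloro‑N‑tert‑butyl‑3,5‑bis(trifluoromethyl)benzamide, Cs2CO3, PhH, 55 °C, visible light
Reagents that add atoms: the N‑chloroamide, CC(C)(C)N(Cl)C(=O)c1cc(cc(c1)C(F)(F)F)C(F)(F)F (Cl)
Why: Amidyl‑radical C–H chlorination picks the least hindered, most electron‑rich methylene (C2, remote from the lactone) and gives the equatorial 2α‑chloride under substrate control.

**Step 2**
Reactants: **2**
Product: **3** 11α‑hydroxy‑2α‑chlorosclareolide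
Conditions: KHMDS, THF, −78 °C; then O2, P(OEt)3
Reagents that add atoms: dioxygen, O=O
Why: Lactone enolate oxidation; the electrophile enters C11 from the α face (cis to H‑9), because the β face is blocked by C10 and the axial C8/C10 methyls.

**Step 3**
Reactants: **3**
Product: **4** 11β‑hydroxy‑2α‑chlorosclareolide
Conditions: Tf2O, pyridine, CH2Cl2, −20 °C; then KNO2, 18‑crown‑6, DMF, rt; aqueous work‑up
Reagents that add atoms: potassium nitrite, [K+].[O-]N=O (supplies the new C11 oxygen)
Why: Lattrell–Dax inversion (SN2 of the α‑triflyloxy lactone by nitrite, then nitrite ester hydrolysis) gives the 11β carbinol, which is the epimer the chair Claisen needs; the 11α alcohol would give 13‑epi.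

**Step 4**
Reactants: **4**
Product: **5** 11β‑hydroxy lactol (C12 anomers)
Conditions: DIBAL‑H (2.5 equiv), CH2Cl2, −78 °C
Reagents that add atoms: none
Why: Partial reduction of the γ‑lactone stops at the lactol, a masked α‑hydroxy aldehyde; C11 is untouched.

**Step 5**
Reactants: **5**; **6** ethyl (triphenylphosphoranylidene)acetate
Product: **7** ethyl (E)‑γ‑hydroxy enoate (8α‑OH, 11β‑OH, E‑C12=C13, C16 = CO2Et)
Conditions: **6** (2 equiv), PhCO2H (cat.), toluene, 60 °C
Reagents that add atoms: **6**, CCOC(=O)C=P(c1ccccc1)(c1ccccc1)c1ccccc1 (adds C13 and C16O2Et)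
Why: Wittig olefination of the lactol's open form with a stabilized ylide gives the E‑enoate under neutral conditions, which limits oxa‑Michael closure by the 8‑OH. Any Z isomer lactonizes to a butenolide and is removed.

**Step 6 (key step)**
Reactants: **7**; **8** N,N‑dimethylacetamide dimethyl acetal
Product: **9** (13R)‑γ,δ‑unsaturated dimethylamide ethyl ester (E‑C11=C12, 8α‑OH)
Conditions: **8** (5 equiv), xylenes, 130 °C, MeOH distilled off
Reagents that add atoms: **8**, CN(C)C(C)(OC)OC (adds C14H2–C15(=O)NMe2)
Why: Eschenmoser–Claisen [3,3] rearrangement through a chair transition state with the decalin pseudo‑equatorial gives the E‑C11=C12 alkene and forms C13–C14 on the face from which the C11–O bond leaves. The 11β carbinol with the E‑enoate therefore gives 13R.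

**Step 7**
Reactants: **9**
Product: **10** trans iodolactone (C12–O lactone, C11–I, C16 = CO2Et)
Conditions: I2 (3 equiv), THF/H2O (2:1), 0 °C → rt, dark
Reagents that add atoms: iodine, II; water, O (becomes the lactone C15 carbonyl oxygen)
Why: In this 5‑exo iodolactonization the amide oxygen outcompetes the ester and the tertiary 8‑OH. Anti addition closes the ring with C12–O trans to the C13 ester (both substituents pseudo‑equatorial), which sets 12R. The cis isomer cannot be corrected later, so this selectivity matters.

**Step 8**
Reactants: **10**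
Product: **11** ethyl trans‑(12S,13R)‑lactone carboxylate (8α‑OH)
Conditions: Bu3SnH (1.2 equiv), AIBN (cat.), PhH, 80 °C
Reagents that add atoms: none
Why: Radical deiodination; the C–I bond reduces orders of magnitude faster than the secondary C2–Cl, and C11 becomes CH2.

**Step 9**
Reactants: **11**
Product: **12** Δ7 alkene (8‑methyl, C7=C8) lactone ester
Conditions: p‑TsOH·H2O (0.2 equiv), toluene, 80 °C
Reagents that add atoms: none
Why: E1 dehydration of the tertiary 8α‑ol; the endocyclic trisubstituted Δ7 alkene is expected as the major Zaitsev product, by analogy to the drimenyl series, and is separated from minor Δ8(9) and Δ8(17) isomers.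

**Step 10**
Reactants: **12**
Product: **13** 7‑en‑6‑one lactone ester
Conditions: CrO3, 3,5‑dimethylpyrazole, CH2Cl2, −20 °C
Reagents that add atoms: chromium trioxide, O=[Cr](=O)=O (O at C6)
Why: Allylic oxidation of the only allylic methylene (C6) gives the enone. C12–O is masked as the lactone, C5 stays trans (the thermodynamic epimer), and no other oxidizable alcohol is present.

**Step 11**
Reactants: **13**
Product: **14** Δ7‑6‑oxo hydroxy succinimide (conjugated isomer of the target)
Conditions: NH3 (7 M in MeOH), sealed tube, rt → 45 °C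
Reagents that add atoms: ammonia, N
Why: Ammonolysis of the γ‑lactone frees the C12 alcohol and gives the C15 primary amide, which closes 5‑exo onto the C16 ethyl ester to form the imide. The hindered β,β‑disubstituted enone is inert and C12/C13 are not touched.

**Step 12**
Reactants: **14**
Product: **15** haterumaimide G
Conditions: LDA (4 equiv), THF/DMPU, −78 °C, 45 min; inverse quench into AcOH/THF at −78 °C; buffered work‑up
Reagents that add atoms: none
Why: Deconjugation by kinetic protonation. After N–H and O–H deprotonation, the accessible C17 methyl is removed in preference to the hindered C5–H and C9–H, and the exocyclic dienolate is protonated at C7 to give the β,γ‑unsaturated ketone with the 8(17) methylene. The imide N‑anion protects C13/C14 from enolization.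

## Compound list

1 | (+)‑Sclareolide | C[C@@]12CC[C@H]3C(C)(C)CCC[C@]3(C)[C@H]1CC(=O)O2 | starting material
2 | 2α‑Chlorosclareolide | C[C@@]12CC[C@H]3C(C)(C)C[C@H](Cl)C[C@]3(C)[C@H]1CC(=O)O2 | intermediate
3 | 11α‑Hydroxy‑2α‑chlorosclareolide | C[C@@]12CC[C@H]3C(C)(C)C[C@H](Cl)C[C@]3(C)[C@H]1[C@H](O)C(=O)O2 | intermediate
4 | 11β‑Hydroxy‑2α‑chlorosclareolide | C[C@@]12CC[C@H]3C(C)(C)C[C@H](Cl)C[C@]3(C)[C@H]1[C@@H](O)C(=O)O2 | intermediate
5 | 11β‑Hydroxy lactol (C12 anomers) | C[C@@]12CC[C@H]3C(C)(C)C[C@H](Cl)C[C@]3(C)[C@H]1[C@@H](O)C(O)O2 | intermediate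
6 | Ethyl (triphenylphosphoranylidene)acetate | CCOC(=O)C=P(c1ccccc1)(c1ccccc1)c1ccccc1 | starting material
7 | Ethyl (E)‑γ‑hydroxy enoate, 8α,11β‑diol | C[C@@]1(O)CC[C@H]2C(C)(C)C[C@H](Cl)C[C@]2(C)[C@H]1[C@@H](O)/C=C/C(=O)OCC | intermediate
8 | N,N‑Dimethylacetamide dimethyl acetal | CN(C)C(C)(OC)OC | starting material
9 | (13R)‑E‑11‑ene dimethylamide ethyl ester, 8α‑ol | C[C@@]1(O)CC[C@H]2C(C)(C)C[C@H](Cl)C[C@]2(C)[C@H]1/C=C/[C@H](C(=O)OCC)CC(=O)N(C)C | intermediate
10 | 11‑Iodo trans‑lactone ethyl ester, 8α‑ol | C[C@@]1(O)CC[C@H]2C(C)(C)C[C@H](Cl)C[C@]2(C)[C@H]1[C@H](I)[C@@H]3OC(=O)C[C@H]3C(=O)OCC | intermediate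
11 | trans‑(12S,13R)‑Lactone ethyl ester, 8α‑ol | C[C@@]1(O)CC[C@H]2C(C)(C)C[C@H](Cl)C[C@]2(C)[C@H]1C[C@@H]3OC(=O)C[C@H]3C(=O)OCC | intermediate
12 | Δ7 lactone ethyl ester | CC1=CC[C@H]2C(C)(C)C[C@H](Cl)C[C@]2(C)[C@H]1C[C@@H]3OC(=O)C[C@H]3C(=O)OCC | intermediate
13 | 7‑En‑6‑one lactone ethyl ester | CC1=CC(=O)[C@H]2C(C)(C)C[C@H](Cl)C[C@]2(C)[C@H]1C[C@@H]3OC(=O)C[C@H]3C(=O)OCC | intermediate
14 | Δ7‑6‑Oxo hydroxy succinimide | CC1=CC(=O)[C@H]2C(C)(C)C[C@H](Cl)C[C@]2(C)[C@H]1C[C@H](O)[C@H]1CC(=O)NC1=O | intermediate
15 | Haterumaimide G | C=C1CC(=O)[C@H]2C(C)(C)C[C@H](Cl)C[C@]2(C)[C@H]1C[C@H](O)[C@H]1CC(=O)NC1=O | target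

## Summary

Total steps: 12. Longest linear sequence: 12 (fully linear from sclareolide).

Steps most likely to fail, each with a fallback that changes the approach:

1. **Step 12 (deconjugation).** Deprotonation could occur at C9 or C5 instead of C17, the C12 alkoxide could add to C8, and the product can re‑conjugate.
   Fallback: drop the enolate endgame. From **13**, build a 6‑O‑silyl‑8α‑ol (nucleophilic epoxidation, reductive epoxide opening, ketone reduction, silylation), form the 8(17) alkene by E2 dehydration with SOCl2/pyridine, form the imide, and finish with a neutral desilylation and Dess–Martin oxidation of the homoallylic C6 alcohol.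
2. **Step 9 (Δ7‑selective dehydration).** E1 conditions may give too much Δ8(9) or Δ8(17) alkene, and only the Δ7 isomer leads to C6 oxidation in step 10.
   Fallback: do a kinetic E2 dehydration to the 8(17) alkene (SOCl2, pyridine, −78 °C), then a radical hydrogen‑atom‑transfer isomerization (Co(salen) catalyst, PhSiH3) to the Δ7 alkene.
3. **Step 6 (Claisen on the unprotected diol enoate).** The 8‑OH could add to C12 of the enoate (oxa‑Michael), or the product could isomerize to the conjugated alkylidene succinate.
   Fallback: keep the [3,3] step but change the substrate. Carry C16 as a non‑electrophilic allylic silyl ether (CH2OTBS in place of CO2Et), run an Ireland–Claisen rearrangement of the 11‑acetate, and oxidize C16 to the carboxyl after lactonization.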